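**Retrosynthetic overview**
- Feature: ring A is a symmetric 6,7-dioxygenated benzene. Its neighbouring carbons C8a and C4a each stand para to an oxygen, so both ends (C1 and C4) of the chain C1–C2–C3–C4 can be joined to veratrole as electrophiles.
- Key disconnection: C1–C8a and C4–C4a are made in one operation, which closes ring B. The bis-electrophile is a γ-lactone (C1–O–C(=O)–C3) carrying C4 as a methoxymethylene group and ring C as a tris(benzyloxy)phenyl group.
- Lactone: Evans syn-aldol of a succinate imide, hydroperoxide cleavage, formylation of the acid dianion, double O-methylation.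
- Stereochemical relay: the aldol centre C2 sends veratrole to the C1 face anti to the acrylate arm (1,2-cis). C1 then resets C2 by base equilibration to the 1,2-trans series, which calls for the (S)-auxiliary.
- Ring order: temporary lactone, then ring B onto ring A, then the pyrone from ring C (debenzylation, peracid intradiol cleavage, enol lactonisation). Ring A is unmasked last.

Key step: step 6

Remark: C1–C4, C4a and C8a are dihydronaphthalene locants and are used for the same carbons in all earlier intermediates; tetrahydrofuran locants appear only in lactone names; ring C is the pendant ring that becomes the pyrone.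

**Step 1**
Reactants: 1 (S)-4-benzyl-2-oxazolidinone; 2 methyl 4-chloro-4-oxobutanoate
Product: 3 methyl 4-[(4S)-4-benzyl-2-oxo-1,3-oxazolidin-3-yl]-4-oxobutanoate
Conditions: n-BuLi, THF, −78 °C; then 2, −78 → 0 °C
Reagents that add atoms: none
Why: N-acylation of the lithiated oxazolidinone by the acid chloride is the standard imide formation, and the methyl ester is far less electrophilic at this temperature.

**Step 2**
Reactants: 3 imide; 4 3,4,5-tris(benzyloxy)benzaldehyde
Product: 6 (4S)-4-benzyl-3-{[(2S,3S)-5-oxo-2-[3,4,5-tris(benzyloxy)phenyl]tetrahydrofuran-3-yl]carbonyl}-1,3-oxazolidin-2-one, via syn-aldol adduct 5 (not isolated)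
Conditions: Bu2BOSO2CF3, Et3N, CH2Cl2, −78 → 0 °C; 4, −78 °C → rt; pH 7 buffer, MeOH, H2O2, 0 °C
Reagents that add atoms: none
Why: In this Evans syn-aldol the Z-boron enolate reacts through a Zimmerman–Traxler chair on the face away from the benzyl group, which sets C2 and C1 (both S as lactone locants 3 and 2), and the boron aldolate then closes on the methyl ester to give the trans γ-lactone.

**Step 3**
Reactants: 6 lactone imide
Product: 7 (2S,3S)-5-oxo-2-[3,4,5-tris(benzyloxy)phenyl]tetrahydrofuran-3-carboxylic acid
Conditions: LiOH, H2O2, THF–H2O, 0 °C; Na2SO3; HCl to pH 2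
Reagents that add atoms: hydrogen peroxide, OO
Why: In this hydroperoxide cleavage of an N-acyloxazolidinone the hydroperoxide attacks the exocyclic imide carbonyl without epimerising C2, and any lactone that opens closes again on acidification.

**Step 4**
Reactants: 7 lactone acid
Product: 8 (2S,3S)-4-(hydroxymethylene)-5-oxo-2-[3,4,5-tris(benzyloxy)phenyl]tetrahydrofuran-3-carboxylic acid (enol of the 4-formyl lactone)
Conditions: LiN(SiMe3)2 (2.3 equiv), THF, −78 °C; HCO2Me, −78 → −20 °C; cold 1 M HCl
Reagents that add atoms: methyl formate, COC=O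
Why: In this Claisen-type formylation of a lactone enolate the carboxylate formed first makes C2–H non-acidic, so the Stobbe-type E1cB opening of C1–O that a paraconic ester would suffer cannot start, and the C3 enolate is formylated and held as its stable enolate until work-up.

**Step 5**
Reactants: 8 hydroxymethylene acid
Product: 9 methyl (2S,3S,4E)-4-(methoxymethylene)-5-oxo-2-[3,4,5-tris(benzyloxy)phenyl]tetrahydrofuran-3-carboxylate
Conditions: Me3SiCHN2 (excess), toluene–MeOH, 0 °C → rt
Reagents that add atoms: (trimethylsilyl)diazomethane, C[Si](C)(C)C=[N+]=[N-]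
Why: Base-free diazoalkane O-methylation of the carboxylic acid and the vinylogous acid leaves C2–H untouched, and the enol ether geometry does not matter because C4 passes through sp3 in step 6.

**Step 6**
Reactants: 9 methoxymethylene lactone; 10 veratrole
Product: 12 (1R,2R)-6,7-dimethoxy-2-(methoxycarbonyl)-1-[3,4,5-tris(benzyloxy)phenyl]-1,2-dihydronaphthalene-3-carboxylic acid (1,2-cis), via open-chain silyl ester 11 (not isolated)
Conditions: 10 (5 equiv), Me3SiOSO2CF3 (2.5 equiv), CH2Cl2, −60 → 0 °C; pH 4 buffer
Reagents that add atoms: none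
Why: Proposed new method: Me3SiOSO2CF3 silylates the lactone carbonyl oxygen (a vinylogous carbonate and the most basic site), the benzylic C1–O bond ionises to a cation stabilised by the para benzyloxy group of ring C, veratrole attacks it para to one methoxy group (C1–C8a, giving 11), and the CF3SO3H released then activates the β-methoxyacrylate at its carbonyl oxygen so that C4 is attacked by the ring A carbon next to C8a, para to the second methoxy group (C4–C4a), before methanol is lost and C3=C4 is restored. The closest known reaction types are the Friedel–Crafts alkylation of arenes with γ-aryl-γ-butyrolactones and the acid cyclodehydration of α-(hydroxymethylene or alkoxymethylene)-γ-arylbutyrates to 3,4-dihydro-2-naphthoates, and their union in one flask on one lactone is untested. Ring B closes 6-endo-trig when counted on C3=C4 (6-exo-trig when counted on the MeO+=C4 resonance form), a favoured mode either way. C1 is controlled by C2: 1,3-allylic strain holds C2–H in the cation plane beside ring C, the acrylate arm that still carries the departed silyl carboxylate covers one face, and the arene enters from the other face next to the small ester carbonyl, which means inversion at C1 and a 1,2-cis ring (1R,2R), the sense known for intermolecular arylation of α-branched benzylic cations. Beyond this facial selectivity the step needs para regiochemistry for both bonds, secured by the two methoxy groups, and closure onto ring A instead of ring C, secured because each ortho carbon of ring C is wedged between C1 and an in-plane benzyloxy group, as in the classical closures of diarylmethylsuccinic half-esters that choose the 3,4-dioxygenated ring. Excess veratrole and low temperature serve to outrun loss of the C2 proton and benzyl transfer, and aryl benzyl ethers are known to survive silyl triflates at such temperatures.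

**Step 7**
Reactants: 12 cis half-ester
Product: 14 (1R,2S)-6,7-dimethoxy-1-[3,4,5-tris(benzyloxy)phenyl]-1,2-dihydronaphthalene-2,3-dicarboxylic acid, via trans half-ester 13 (not isolated)
Conditions: NaOMe, MeOH, 55 °C, argon; then 2 M NaOH, 55 °C; HCl to pH 2
Reagents that add atoms: sodium hydroxide, [Na+].[OH-]
Why: Methoxide reversibly removes C2–H (α to the ester and allylic) while the C1–H stays untouched, so C1 now dictates C2 and thermodynamic epimerisation should settle on the 1,2-trans half-ester with ring C and the ester both pseudo-axial (no peri strain with C8–H and no 1,2-allylic strain with the C3 carboxylate), after which hydroxide saponifies the ester at a stage where no base-labile pyrone exists.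

**Step 8**
Reactants: 14 trans diacid
Product: 15 (1R,2S)-6,7-dimethoxy-1-(3,4,5-trihydroxyphenyl)-1,2-dihydronaphthalene-2,3-dicarboxylic acid
Conditions: BCl3, C6HMe5, CH2Cl2, −78 °C; then THF–H2O
Reagents that add atoms: none
Why: Lewis-acid cleavage of aryl benzyl ethers with pentamethylbenzene as a non-basic cation scavenger spares the methyl ethers at −78 °C and, unlike hydrogenolysis, leaves C3=C4 intact.

**Step 9**
Reactants: 15 pyrogallol diacid
Product: 17 (1R,2S)-1-(6-carboxy-2-oxo-2H-pyran-4-yl)-6,7-dimethoxy-1,2-dihydronaphthalene-2,3-dicarboxylic acid, via ring-opened oxo acid 16 (not isolated)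
Conditions: CH3CO3H (2.2 equiv), AcOH, 10 °C → rt, dark; then H2SO4 (cat.), 40 °C
Reagents that add atoms: peracetic acid, CC(=O)OO
Why: Peracid intradiol cleavage of a pyrogallol (hydroxy-o-quinone, Baeyer–Villiger-type oxygen insertion, opening) gives the 2-hydroxymuconic acid or its keto form, whose enol oxygen is acylated by the cis-placed carboxyl group to form the 2-pyrone-6-carboxylic acid, while the etherified and acrylate-deactivated ring A reacts far more slowly.

**Step 10**
Reactants: 17 pyrone dimethyl ether
Product: 18 (1R,2S)-1-(6-carboxy-2-oxo-2H-pyran-4-yl)-6,7-dihydroxy-1,2-dihydronaphthalene-2,3-dicarboxylic acid (target)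
Conditions: BBr3 (excess), CH2Cl2, −78 °C → rt; ice–water; reversed-phase chromatography
Reagents that add atoms: none
Why: BBr3 cleavage of aryl methyl ethers needs no base, so the pyrone, the three acids and the C2 centre should persist.

**Compound list**
1 | (S)-4-benzyl-2-oxazolidinone | O=C1N[C@@H](Cc2ccccc2)CO1 | starting material
2 | methyl 4-chloro-4-oxobutanoate | COC(=O)CCC(=O)Cl | starting material
3 | methyl 4-[(4S)-4-benzyl-2-oxo-1,3-oxazolidin-3-yl]-4-oxobutanoate | COC(=O)CCC(=O)N1[C@@H](Cc2ccccc2)COC1=O | intermediate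
4 | 3,4,5-tris(benzyloxy)benzaldehyde | O=Cc1cc(OCc2ccccc2)c(OCc2ccccc2)c(OCc2ccccc2)c1 | starting material
5 | syn-aldol adduct (α-carbon S, carbinol S, auxiliary S) | COC(=O)C[C@@H]([C@H](O)c1cc(OCc2ccccc2)c(OCc2ccccc2)c(OCc2ccccc2)c1)C(=O)N1[C@@H](Cc2ccccc2)COC1=O | intermediate
6 | trans (2S,3S)-lactone imide | O=C1C[C@H](C(=O)N2[C@@H](Cc3ccccc3)COC2=O)[C@@H](c2cc(OCc3ccccc3)c(OCc3ccccc3)c(OCc3ccccc3)c2)O1 | intermediate
7 | (2S,3S)-5-oxo-2-[3,4,5-tris(benzyloxy)phenyl]tetrahydrofuran-3-carboxylic acid | O=C1C[C@H](C(=O)O)[C@@H](c2cc(OCc3ccccc3)c(OCc3ccccc3)c(OCc3ccccc3)c2)O1 | intermediate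
8 | (2S,3S)-4-(hydroxymethylene) lactone acid (enol geometry mobile) | OC=C1C(=O)O[C@H](c2cc(OCc3ccccc3)c(OCc3ccccc3)c(OCc3ccccc3)c2)[C@H]1C(=O)O | intermediate
9 | methyl (2S,3S,4E)-4-(methoxymethylene)-5-oxo-2-[3,4,5-tris(benzyloxy)phenyl]tetrahydrofuran-3-carboxylate | CO/C=C1/C(=O)O[C@H](c2cc(OCc3ccccc3)c(OCc3ccccc3)c(OCc3ccccc3)c2)[C@H]1C(=O)OC | intermediate
10 | veratrole | COc1ccccc1OC | starting material
11 | trimethylsilyl (2E,3R,4S)-4-(3,4-dimethoxyphenyl)-3-(methoxycarbonyl)-2-(methoxymethylene)-4-[3,4,5-tris(benzyloxy)phenyl]butanoate | CO/C=C(/C(=O)O[Si](C)(C)C)[C@H](C(=O)OC)[C@@H](c1ccc(OC)c(OC)c1)c1cc(OCc2ccccc2)c(OCc2ccccc2)c(OCc2ccccc2)c1 | intermediate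
12 | (1R,2R)-cis half-ester (C3 acid, C2 methyl ester) | O=C(O)C1=Cc2cc(OC)c(OC)cc2[C@@H](c2cc(OCc3ccccc3)c(OCc3ccccc3)c(OCc3ccccc3)c2)[C@H]1C(=O)OC | intermediate
13 | (1R,2S)-trans half-ester (C3 acid, C2 methyl ester) | O=C(O)C1=Cc2cc(OC)c(OC)cc2[C@@H](c2cc(OCc3ccccc3)c(OCc3ccccc3)c(OCc3ccccc3)c2)[C@@H]1C(=O)OC | intermediate
14 | (1R,2S)-trans diacid, ring C tribenzyl ether | O=C(O)C1=Cc2cc(OC)c(OC)cc2[C@@H](c2cc(OCc3ccccc3)c(OCc3ccccc3)c(OCc3ccccc3)c2)[C@@H]1C(=O)O | intermediate
15 | (1R,2S)-trans diacid, ring C free pyrogallol | O=C(O)C1=Cc2cc(OC)c(OC)cc2[C@@H](c2cc(O)c(O)c(O)c2)[C@@H]1C(=O)O | intermediate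
16 | ring-opened 4-substituted 2-oxohex-4-enedioic acid (keto form of the 2-hydroxymuconic acid; CH2 and CO2H cis on the C=C) | O=C(O)C1=Cc2cc(OC)c(OC)cc2[C@@H](C(/CC(=O)C(=O)O)=C/C(=O)O)[C@@H]1C(=O)O | intermediate
17 | (1R,2S)-pyrone triacid, ring A dimethyl ether | O=C(O)C1=Cc2cc(OC)c(OC)cc2[C@@H](c2cc(C(=O)O)oc(=O)c2)[C@@H]1C(=O)O | intermediate
18 | CNP0195322.1 | O=C(O)C1=Cc2cc(O)c(O)cc2[C@@H](c2cc(C(=O)O)oc(=O)c2)[C@@H]1C(=O)O | target

Total step count: 10. Longest linear sequence: 10 (from 1 or 2 to 18).

**Steps most likely to fail**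

**1. Step 6.**
- What may go wrong: the open C1 cation may be captured with poor facial selectivity. It may lose the C2 proton, which erases the only controlling centre. It may close onto ring C, or benzyl groups may migrate to veratrole.
- Fallback (known chemistry): C4–C4a is bought in with veratraldehyde and C1–C8a becomes the ring-closing bond. That closure gives the 1,2-trans ring directly, so the antipodal aldol series is needed.
- It sets out from 2 and 4. Steps 1 to 3 are repeated with (R)-4-benzyl-2-oxazolidinone to give the imide F1, the syn-aldol adduct F2 (not isolated), the lactone imide F3 and the (2R,3R)-acid F4.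
- The dianion of F4 (LiN(SiMe3)2, THF, −78 °C) is added to 3,4-dimethoxybenzaldehyde to give the aldol acid F5. Me3SiCHN2 converts this into the methyl ester F6.
- CF3CO2H in CH2Cl2 dehydrates F6 to the (E)-benzylidene lactone F7 (not isolated). It then ionises C1–O for an intramolecular Friedel–Crafts closure, as known for benzylidene γ-aryl lactones in dihydronaphthalene lignan work.
- The fallback comes back to the route at 13, which is saponified as in step 7.

**2. Step 9.**
- What may go wrong: the peracid may go on to attack C3=C4 or ring A, or the hydroxyquinone may oligomerise before oxygen insertion.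
- Fallback: the two oxidation events are separated. It sets out from 15.
- NaIO4 in aqueous acetonitrile at 0 °C gives the isolable 3-hydroxy-o-quinone F8.
- One equivalent of 3-chloroperbenzoic acid in CH2Cl2 then inserts oxygen to give the hydroxymuconic anhydride F9.
- F9 is opened and relactonised in wet acetic acid. The fallback comes back at 17.

**3. Step 7.**
- What may go wrong: the extended enolate may be reprotonated at C4, moving the double bond to C2=C3. It may be oxidised by traces of air to the naphthalene. Saponification may also outrun equilibration and freeze the cis series.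
- Fallback: the neutral diester is equilibrated with an amine base instead of the carboxylate salt with alkoxide. It sets out from 12.
- Me3SiCHN2 gives the cis dimethyl ester F10. 1,8-Diazabicyclo[5.4.0]undec-7-ene in toluene at 60 °C equilibrates it to the trans dimethyl ester F11, which is purified.
- LiOH in THF–H2O at rt cleaves both esters. The fallback comes back at 14.

**Further compounds**
F1 | step 6 | methyl 4-[(4R)-4-benzyl-2-oxo-1,3-oxazolidin-3-yl]-4-oxobutanoate | COC(=O)CCC(=O)N1[C@H](Cc2ccccc2)COC1=O
F2 | step 6 | syn-aldol adduct of the (R) series | COC(=O)C[C@H]([C@@H](O)c1cc(OCc2ccccc2)c(OCc2ccccc2)c(OCc2ccccc2)c1)C(=O)N1[C@H](Cc2ccccc2)COC1=O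
F3 | step 6 | trans (2R,3R)-lactone imide | O=C1C[C@@H](C(=O)N2[C@H](Cc3ccccc3)COC2=O)[C@H](c2cc(OCc3ccccc3)c(OCc3ccccc3)c(OCc3ccccc3)c2)O1
F4 | step 6 | (2R,3R)-5-oxo-2-[3,4,5-tris(benzyloxy)phenyl]tetrahydrofuran-3-carboxylic acid | O=C1C[C@@H](C(=O)O)[C@H](c2cc(OCc3ccccc3)c(OCc3ccccc3)c(OCc3ccccc3)c2)O1
F5 | step 6 | (2R,3R)-4-[(3,4-dimethoxyphenyl)(hydroxy)methyl] lactone acid (epimers at C4 and carbinol) | COc1ccc(C(O)C2C(=O)O[C@@H](c3cc(OCc4ccccc4)c(OCc4ccccc4)c(OCc4ccccc4)c3)[C@@H]2C(=O)O)cc1OC
F6 | step 6 | methyl ester of F5 | COc1ccc(C(O)C2C(=O)O[C@@H](c3cc(OCc4ccccc4)c(OCc4ccccc4)c(OCc4ccccc4)c3)[C@@H]2C(=O)OC)cc1OC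
F7 | step 6 | methyl (2R,3R,4E)-4-(3,4-dimethoxybenzylidene)-5-oxo-2-[3,4,5-tris(benzyloxy)phenyl]tetrahydrofuran-3-carboxylate | COc1ccc(/C=C2/C(=O)O[C@@H](c3cc(OCc4ccccc4)c(OCc4ccccc4)c(OCc4ccccc4)c3)[C@@H]2C(=O)OC)cc1OC
F8 | step 9 | 3-hydroxy-o-quinone of 15 | O=C(O)C1=Cc2cc(OC)c(OC)cc2[C@@H](C2=CC(=O)C(=O)C(O)=C2)[C@@H]1C(=O)O
F9 | step 9 | hydroxymuconic anhydride (3-hydroxyoxepine-2,7-dione) | O=C(O)C1=Cc2cc(OC)c(OC)cc2[C@@H](C2=CC(=O)OC(=O)C(O)=C2)[C@@H]1C(=O)O
F10 | step 7 | (1R,2R)-cis dimethyl ester | COC(=O)C1=Cc2cc(OC)c(OC)cc2[C@@H](c2cc(OCc3ccccc3)c(OCc3ccccc3)c(OCc3ccccc3)c2)[C@H]1C(=O)OC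
F11 | step 7 | (1R,2S)-trans dimethyl ester | COC(=O)C1=Cc2cc(OC)c(OC)cc2[C@@H](c2cc(OCc3ccccc3)c(OCc3ccccc3)c(OCc3ccccc3)c2)[C@@H]1C(=O)OC
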